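(Readings and results were generated by integration from invented constants; noise was put on by code.)

| flask | E | J | remark | time |
|---|---|---|---|---|
| ochre | 0.20 M | 0.285 M | run made earlier |  |
| teal | 0.45 M | 0.285 M | run made earlier |  |
| flask | 0.30 M | 0.285 M |  | 10 min |

| run | time / min | Q / % | E / % |
|---|---|---|---|
| ochre | 0.333 | 100 | 4 |
| ochre | 1.00 | 102 | 0 |
| ochre | 1.50 | 102 | 0 |
| ochre | 2.50 | 100 | 0 |
| ochre | 4.00 | 99 | 1 |
| ochre | 5.00 | 100 | 0 |
| ochre | 6.00 | 98 | 0 |
| teal | 0.833 | 62 | 38 |
| teal | 1.50 | 61 | 36 |
| teal | 2.50 | 65 | 36 |
| teal | 3.00 | 63 | 37 |
| teal | 4.00 | 63 | 37 |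
| teal | 5.00 | 62 | 36 |
| teal | 6.00 | 62 | 39 |

(readings scatter by 1.5 percentage points)

- each molecule carries two end groups: a chain counts once for every two ends that are left, dead ends included; the units are half of the end groups of the two monomers charged
- the numbers in the tables scatter by 1.5 percentage points (one standard deviation)

* average number of monomer units in a chain (unreacted monomers counted as chains of one) at 10 min
* part of the E that has reacted at 10 min

1. I took the easy step first: one E and one J make one link Q. Ochre ended with Q near the E charged, and teal with Q near the J charged.

2. In teal, E was charged over J, so I averaged its Q and its E used. That gave c_Q = 0.283 M, short of the J charged by 0.00246 M. This gap is a reading: 0.55 percentage points of the E charged, with a scatter of 0.4 points.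

3. I took the gap as J lost to dead ends by a first-order step, constant k_d, beside the coupling, constant k. Dead ends form at k_d c_J and links at k c_E c_J. Dividing one rate by the other removes c_J and time: dead ends per link = κ/c_E, with κ = k_d/k.

4. Summed over a run that uses up J, the dead ends are D = κ ln(c_E at start / c_E at end). Teal reads κ = 0.00249 M, the leak concentration: the c_E at which J splits evenly between the two paths.

5. In the flask, J is the limiting reagent, 0.285 M against 0.30 M of E, so c_E at the end is the excess plus D. Solving gives D = 0.00658 M. Chains are half the ends left, E ends and dead ends, and units are half the ends charged. My reckoning therefore gave dp 20.8 and c 92.8%, both carrying the gap's scatter.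

6. The forecast gave dp 32 and c 94.5%. Of the flask's progress it wrote: "only a reverse reaction could limit it".

The flask gave dp 16.4 and c 91.5%, a dp lower than mine and the forecast's. After 10.0 min it held 0.0104 M of L, the dead ends, with J at 0% of its charge. In this flask, κ gives 0.00830 dead ends per link at the start, and more, 0.0982, at the E left at the end.

    J → L (k = 0.00837 s⁻¹)
    E + J → Q (k = 1.99 L mol⁻¹ s⁻¹)

For a neighbour flask, the same recipe but with 0.11 M of J, κ gives D = 0.00112 M, so dp 2.13 and c 36.3%. The computed neighbour flask gave dp 2.12 and c 36.0%.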